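**Assumption:** the target, 1,2-bis(2,3,6-tribromo-4,5-dihydroxyphenyl)ethane, has no stereogenic element (it is achiral and symmetric), so no enantiocontrol is needed and the SMILES is taken as written.

**Retrosynthetic overview**
- The six aryl C–Br bonds are removed last: the target comes from 3,3',4,4'-tetrahydroxybibenzyl by exhaustive electrophilic bromination.
- The bis-catechol comes from its tetramethyl ether (O-demethylation), that from (Z)-3,3',4,4'-tetramethoxystilbene (hydrogenation), and that from an α-arylcinnamic acid (decarboxylation).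
- Key C–C disconnection: the central C=C of the α-arylcinnamic acid, made by a Perkin-type aldol condensation of 3,4-dimethoxyphenylacetic acid (enolate partner) with 3,4-dimethoxybenzaldehyde.
- No ring is formed in the route; both benzene rings come intact from the two starting materials.

**Route**

Step 1
Reactants: 1 3,4-dimethoxyphenylacetic acid; 2 3,4-dimethoxybenzaldehyde
Product: 5 (E)-2,3-bis(3,4-dimethoxyphenyl)acrylic acid, via mixed anhydride 3 (not isolated), via β-acetoxy acid 4 (not isolated)
Conditions: Ac2O (3 equiv), Et3N (2 equiv), 110 °C, 24 h; then H2O, 100 °C; aq K2CO3 extraction, acidify with HCl, recrystallise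
Reagents that add atoms: none
Why: Perkin (Oglialoro) aldol condensation, in which the enolate of mixed anhydride 3 adds to the non-enolisable aldehyde 2 and acetyl transfer followed by E1cB loss of acetate from 4 gives the thermodynamically favoured E acid (aryl groups cis), with no stereocentre remaining.

Step 2
Reactants: 5 (E)-2,3-bis(3,4-dimethoxyphenyl)acrylic acid
Product: 6 (Z)-1,2-bis(3,4-dimethoxyphenyl)ethene
Conditions: Cu powder (cat.), quinoline, 220 °C, 3 h, N2; dilute HCl wash
Reagents that add atoms: none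
Why: Copper-mediated thermal protodecarboxylation of an α-arylcinnamic acid replaces CO2H by H to give the cis-diaryl (Z) alkene, and any E isomer formed by thermal isomerisation is harmless because the double bond is hydrogenated in step 3.

Step 3
Reactants: 6 (Z)-1,2-bis(3,4-dimethoxyphenyl)ethene
Product: 7 1,2-bis(3,4-dimethoxyphenyl)ethane
Conditions: H2 (1 atm), 10% Pd/C, EtOAc/EtOH, rt
Reagents that add atoms: none
Why: Heterogeneous catalytic hydrogenation of a stilbene C=C is fast and leaves the arenes and aryl methyl ethers untouched, and no stereocentre is created.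

Step 4
Reactants: 7 1,2-bis(3,4-dimethoxyphenyl)ethane
Product: 9 4,4'-(ethane-1,2-diyl)bis(benzene-1,2-diol), via bis(bromodioxaborole) 8 (not isolated)
Conditions: BBr3 (6 equiv), CH2Cl2, −78 °C to rt, 16 h; then ice/H2O, EtOAc extraction under N2
Reagents that add atoms: none
Why: Lewis acid-mediated O-demethylation, in which BBr3 coordinates each ether oxygen, bromide removes the methyl group by SN2 as MeBr, and the cyclic bromoborate 8 is hydrolysed on work-up to the free bis-catechol.

Step 5
Reactants: 9 4,4'-(ethane-1,2-diyl)bis(benzene-1,2-diol)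
Product: 10 1,2-bis(2,3,6-tribromo-4,5-dihydroxyphenyl)ethane
Conditions: Br2 (8 equiv), AcOH, rt then 60 °C, dark, 12 h; then aq NaHSO3/Na2S2O4 work-up, recrystallise
Reagents that add atoms: bromine, BrBr
Why: Exhaustive electrophilic aromatic bromination, in which each strongly activated catechol ring has exactly three free positions so that substitution of all six gives a single constitutional product, and the reductive work-up returns any o-quinone to the catechol.

**Compound list**
1 | 3,4-dimethoxyphenylacetic acid (homoveratric acid) | COc1ccc(CC(=O)O)cc1OC | starting material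
2 | 3,4-dimethoxybenzaldehyde (veratraldehyde) | COc1ccc(C=O)cc1OC | starting material
3 | acetic (3,4-dimethoxyphenyl)acetic anhydride (mixed anhydride) | COc1ccc(CC(=O)OC(C)=O)cc1OC | intermediate
4 | 3-acetoxy-2,3-bis(3,4-dimethoxyphenyl)propanoic acid (racemic, mixture of diastereomers) | COc1ccc(C(OC(C)=O)C(C(=O)O)c2ccc(OC)c(OC)c2)cc1OC | intermediate
5 | (E)-2,3-bis(3,4-dimethoxyphenyl)acrylic acid | COc1ccc(/C=C(/C(=O)O)c2ccc(OC)c(OC)c2)cc1OC | intermediate
6 | (Z)-1,2-bis(3,4-dimethoxyphenyl)ethene | COc1ccc(/C=C\c2ccc(OC)c(OC)c2)cc1OC | intermediate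
7 | 1,2-bis(3,4-dimethoxyphenyl)ethane | COc1ccc(CCc2ccc(OC)c(OC)c2)cc1OC | intermediate
8 | 1,2-bis(2-bromo-1,3,2-benzodioxaborol-5-yl)ethane | BrB1Oc2ccc(CCc3ccc4OB(Br)Oc4c3)cc2O1 | intermediate
9 | 4,4'-(ethane-1,2-diyl)bis(benzene-1,2-diol) | Oc1ccc(CCc2ccc(O)c(O)c2)cc1O | intermediate
10 | 1,2-bis(2,3,6-tribromo-4,5-dihydroxyphenyl)ethane | Oc1c(O)c(Br)c(CCc2c(Br)c(O)c(O)c(Br)c2Br)c(Br)c1Br | target

**Totals:** 5 steps; longest linear sequence 5 steps.

**Steps most likely to fail and fallbacks**

Step 2 (harsh decarboxylation; tarring or incomplete conversion at 220 °C). The fallback sets out from 5 and comes back at 7, bypassing 6. The acrylic acid 5 is hydrogenated (H2, 10% Pd/C, EtOH) to 2,3-bis(3,4-dimethoxyphenyl)propanoic acid F5 (racemic). This is coupled with N-hydroxyphthalimide (N,N'-diisopropylcarbodiimide, DMAP cat., CH2Cl2) to the redox-active ester 1,3-dioxoisoindolin-2-yl 2,3-bis(3,4-dimethoxyphenyl)propanoate F6. Radical reductive decarboxylation (NiCl2·6H2O 10 mol%, 4,4'-di-tert-butyl-2,2'-bipyridine, Zn, PhSiH3, THF/DMF/iPrOH, 40 °C) then gives 7 under mild conditions.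

Step 5 (six-fold bromination of an air-sensitive bis-catechol; risk of incomplete bromination or oxidation to quinones). The fallback sets out from 7 and comes back at 10, changing the order of bromination and deprotection. The tetramethyl ether 7 is brominated exhaustively (Br2 8 equiv, Fe powder cat. giving FeBr3 in the flask, CH2Cl2, 0 °C to reflux) to 1,2-bis(2,3,6-tribromo-4,5-dimethoxyphenyl)ethane F7. BBr3 (CH2Cl2, −78 °C to rt, then H2O) then cleaves the four methyl ethers to give 10, so the free catechol is never exposed to excess bromine.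

Step 1 (Perkin condensation; high temperature, possible low conversion or self-condensation). The fallback sets out from 1 (with 2) and comes back at 5 by a stepwise directed aldol. Acid 1 is esterified (MeOH, H2SO4 cat., reflux) to methyl (3,4-dimethoxyphenyl)acetate F1. Its lithium enolate (LiN(iPr)2, THF, −78 °C) adds to aldehyde 2 to give methyl 3-hydroxy-2,3-bis(3,4-dimethoxyphenyl)propanoate F2 (racemic syn/anti mixture). MsCl/Et3N (CH2Cl2, 0 °C) gives methyl 2,3-bis(3,4-dimethoxyphenyl)-3-(methylsulfonyloxy)propanoate F3, which DBU eliminates (E1cB) to methyl (E)-2,3-bis(3,4-dimethoxyphenyl)acrylate F4. LiOH (THF/MeOH/H2O, 50 °C) returns acid 5; any Z isomer carried along also converges at 7 after steps 2 and 3.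

**Further compounds**
F1 | step 1 | methyl (3,4-dimethoxyphenyl)acetate | COC(=O)Cc1ccc(OC)c(OC)c1
F2 | step 1 | methyl 3-hydroxy-2,3-bis(3,4-dimethoxyphenyl)propanoate (racemic, syn/anti mixture) | COC(=O)C(c1ccc(OC)c(OC)c1)C(O)c1ccc(OC)c(OC)c1
F3 | step 1 | methyl 2,3-bis(3,4-dimethoxyphenyl)-3-(methylsulfonyloxy)propanoate (racemic, mixture of diastereomers) | COC(=O)C(c1ccc(OC)c(OC)c1)C(OS(C)(=O)=O)c1ccc(OC)c(OC)c1
F4 | step 1 | methyl (E)-2,3-bis(3,4-dimethoxyphenyl)acrylate | COC(=O)/C(=C/c1ccc(OC)c(OC)c1)c1ccc(OC)c(OC)c1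
F5 | step 2 | 2,3-bis(3,4-dimethoxyphenyl)propanoic acid (racemic) | COc1ccc(CC(C(=O)O)c2ccc(OC)c(OC)c2)cc1OC
F6 | step 2 | 1,3-dioxoisoindolin-2-yl 2,3-bis(3,4-dimethoxyphenyl)propanoate (racemic) | COc1ccc(CC(C(=O)ON2C(=O)c3ccccc3C2=O)c2ccc(OC)c(OC)c2)cc1OC
F7 | step 5 | 1,2-bis(2,3,6-tribromo-4,5-dimethoxyphenyl)ethane | COc1c(OC)c(Br)c(CCc2c(Br)c(OC)c(OC)c(Br)c2Br)c(Br)c1Br
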